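**Retrosynthetic overview**
1. Numbering as in germacranolides: ring C1–C10 (C4/C5 oxirane, C6 tiglate carbinol, C7/C8 lactone fusion, C9 free carbinol, C10 CHMe), lactone carbons C11–C13. The endgame is O6 tigloylation and O9 desilylation.
2. Key disconnection C6–C7. The carbinol carbon C6 is bonded to C7, the β-carbon of the α-methylene-γ-lactone, so C6(O)–C7–C11(=C13H2) is a homoallylic alcohol whose alkene is exocyclic to the lactone ring. Retro-allylation with transposition gives a C6 epoxy aldehyde and a 3-(bromomethyl)furan-2(5H)-one (endocyclic C7=C11, C13H2Br). Their intramolecular chromium-mediated coupling closes the ten-membered ring, sets C6 and C7 and creates the exo-methylene in one operation.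
3. Butenolide: ring-closing metathesis of the 2-(bromomethyl)acrylate of the C8 vinyl carbinol; C8 from Felkin–Anh vinyl addition to the C8 aldehyde.
4. C4/C5: Sharpless epoxidation of the (E)-allylic alcohol made by carboalumination/hydroxymethylation of a terminal alkyne. C9/C10: Sharpless epoxidation of (2E)-oct-2-en-7-yn-1-ol and C3-selective opening with AlMe3.
5. Ring order: oxirane, then butenolide, then the ten-membered carbocycle (in that step the butenolide becomes the α-methylene lactone).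

Key step: step 13

Remark: the ester is read from the SMILES as the (E)-2-methylbut-2-enoate (tiglate); locants in the Why lines use the germacranolide numbering above.

**Route**

Step 1
Reactants: 1 hex-5-yn-1-ol; 2 ethyl (triphenyl-λ5-phosphanylidene)acetate
Product: 4 ethyl (2E)-oct-2-en-7-ynoate, via hex-5-ynal 3 (not isolated)
Conditions: TEMPO (10 mol%), PhI(OAc)2 (1.1 equiv), CH2Cl2, rt; then 2 (1.3 equiv), rt
Reagents that add atoms: none
Why: The TEMPO/PhI(OAc)2 oxidation stops at aldehyde 3 and leaves the alkyne alone, and the stabilised ylide 2 then gives the (E)-enoate in the same flask (Wittig reaction).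

Step 2
Reactants: 4 ethyl (2E)-oct-2-en-7-ynoate
Product: 5 (2E)-oct-2-en-7-yn-1-ol
Conditions: i-Bu2AlH (2.2 equiv), CH2Cl2, −78 °C to 0 °C; aq. Rochelle salt
Reagents that add atoms: none
Why: Diisobutylaluminium hydride reduces the conjugated ester in the 1,2 sense to the allylic alcohol at low temperature without touching the terminal alkyne or the (E)-alkene.

Step 3
Reactants: 5 (2E)-oct-2-en-7-yn-1-ol
Product: 6 [(2S,3S)-3-(pent-4-yn-1-yl)oxiran-2-yl]methanol
Conditions: Ti(OiPr)4 (10 mol%), L-(+)-diethyl tartrate (12 mol%), t-BuOOH (2 equiv), 4 Å MS, CH2Cl2, −20 °C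
Reagents that add atoms: tert-butyl hydroperoxide CC(C)(C)OO
Why: Sharpless asymmetric epoxidation of the primary (E)-allylic alcohol with L-(+)-diethyl tartrate delivers oxygen to the face that gives the (2S,3S)-epoxy alcohol, which fixes C9 and prepares C10 for inversion.

Step 4
Reactants: 6 [(2S,3S)-3-(pent-4-yn-1-yl)oxiran-2-yl]methanol
Product: 7 (2R,3R)-3-methyloct-7-yne-1,2-diol
Conditions: AlMe3 (3 equiv), hexane/CH2Cl2, 0 °C to rt; aq. Rochelle salt
Reagents that add atoms: trimethylaluminium C[Al](C)C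
Why: AlMe3 forms the aluminium alkoxide of the 2,3-epoxy alcohol and delivers methyl to C3 of the epoxide with inversion (alkylative epoxide opening to the 1,2-diol), which sets the C10 methyl anti to the C9 hydroxyl.

Step 5
Reactants: 7 (2R,3R)-3-methyloct-7-yne-1,2-diol
Product: 8 (2R,3R)-3-methyl-1,2-bis[(triethylsilyl)oxy]oct-7-yne
Conditions: Et3SiCl (2.5 equiv), imidazole (5 equiv), DMF, 0 °C to rt
Reagents that add atoms: chlorotriethylsilane CC[Si](Cl)(CC)CC
Why: Exhaustive silylation with Et3SiCl/imidazole protects the C9 hydroxyl and prepares the primary position for direct oxidation.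

Step 6
Reactants: 8 (2R,3R)-3-methyl-1,2-bis[(triethylsilyl)oxy]oct-7-yne
Product: 9 (2R,3R)-3-methyl-2-[(triethylsilyl)oxy]oct-7-ynal
Conditions: (COCl)2 (4 equiv), DMSO (8 equiv), CH2Cl2, −78 °C to −40 °C; then Et3N (10 equiv), −78 °C to 0 °C
Reagents that add atoms: none
Why: Under Swern conditions the primary triethylsilyl ether is cleaved by the chlorosulfonium salt and oxidised in situ while the secondary triethylsilyl ether is untouched, so the α-silyloxy aldehyde should form without a separate deprotection and without epimerisation of C9 at low temperature.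

Step 7
Reactants: 9 (2R,3R)-3-methyl-2-[(triethylsilyl)oxy]oct-7-ynal
Product: 10 (3S,4R,5R)-5-methyl-4-[(triethylsilyl)oxy]dec-1-en-9-yn-3-ol
Conditions: CH2=CHMgBr (2.5 equiv), THF, −78 °C; aq. NH4Cl at −78 °C
Reagents that add atoms: vinylmagnesium bromide C=C[Mg]Br
Why: Felkin–Anh addition of the vinyl Grignard reagent to the α-silyloxy aldehyde (nucleophile anti to the C9–OSi bond, non-chelating silyl ether) should give mainly the 8,9-anti carbinol and so set C8, the aldehyde reacting at −78 °C faster than the alkyne C–H is deprotonated.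

Step 8
Reactants: 10 (3S,4R,5R)-5-methyl-4-[(triethylsilyl)oxy]dec-1-en-9-yn-3-ol
Product: 12 (2E,7R,8R,9S)-3,7-dimethyl-8-[(triethylsilyl)oxy]undeca-2,10-diene-1,9-diol, via (E)-alkenyldimethylalane 11 (not isolated)
Conditions: AlMe3 (4 equiv), Cp2ZrCl2 (0.3 equiv), CH2Cl2, 0 °C to rt; then (CH2O)n, THF, 0 °C to rt; aq. Rochelle salt
Reagents that add atoms: trimethylaluminium C[Al](C)C; paraformaldehyde (reacts as formaldehyde) C=O
Why: In the Negishi carboalumination Cp2ZrCl2 catalyses syn addition of Me–Al across the terminal alkyne with aluminium on the terminal carbon (11), and the alkenylalane is hydroxymethylated by formaldehyde with retention to the (E)-trisubstituted allylic alcohol, the free C8 hydroxyl being carried as its aluminium alkoxide.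

Step 9
Reactants: 12 (2E,7R,8R,9S)-3,7-dimethyl-8-[(triethylsilyl)oxy]undeca-2,10-diene-1,9-diol
Product: 13 (3S,4R,5R)-8-[(2R,3R)-3-(hydroxymethyl)-2-methyloxiran-2-yl]-5-methyl-4-[(triethylsilyl)oxy]oct-1-en-3-ol
Conditions: Ti(OiPr)4 (10 mol%), D-(−)-diethyl tartrate (12 mol%), t-BuOOH (1.3 equiv), 4 Å MS, CH2Cl2, −25 °C
Reagents that add atoms: tert-butyl hydroperoxide CC(C)(C)OO
Why: Sharpless asymmetric epoxidation with D-(−)-diethyl tartrate gives the (2R,3R)-epoxy alcohol as with geraniol-type substrates and sets C4 and C5, the primary trisubstituted allylic alcohol reacting far faster than the monosubstituted secondary vinyl carbinol at C8.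

Step 10
Reactants: 13 (3S,4R,5R)-8-[(2R,3R)-3-(hydroxymethyl)-2-methyloxiran-2-yl]-5-methyl-4-[(triethylsilyl)oxy]oct-1-en-3-ol
Product: 14 (2S,3R)-3-{(4R,5R,6S)-6-hydroxy-4-methyl-5-[(triethylsilyl)oxy]oct-7-en-1-yl}-3-methyloxirane-2-carbaldehyde
Conditions: TEMPO (10 mol%), PhI(OAc)2 (1.1 equiv), CH2Cl2, 0 °C to rt
Reagents that add atoms: none
Why: The oxoammonium oxidation (TEMPO/PhI(OAc)2) is selective for the primary alcohol over the hindered secondary allylic alcohol and converts 2,3-epoxy alcohols into epoxy aldehydes without epimerisation.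

Step 11
Reactants: 14 (2S,3R)-3-{(4R,5R,6S)-6-hydroxy-4-methyl-5-[(triethylsilyl)oxy]oct-7-en-1-yl}-3-methyloxirane-2-carbaldehyde; 15 2-(bromomethyl)prop-2-enoic acid
Product: 16 (3S,4R,5R)-8-[(2R,3S)-3-formyl-2-methyloxiran-2-yl]-5-methyl-4-[(triethylsilyl)oxy]oct-1-en-3-yl 2-(bromomethyl)prop-2-enoate
Conditions: 15 (1.5 equiv), DCC (1.6 equiv), DMAP (5 mol%), CH2Cl2, 0 °C
Reagents that add atoms: none
Why: Steglich esterification of the secondary C8 alcohol with acid 15 under neutral conditions tolerates the epoxy aldehyde, the silyl ether and the allylic bromide.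

Step 12
Reactants: 16 (3S,4R,5R)-8-[(2R,3S)-3-formyl-2-methyloxiran-2-yl]-5-methyl-4-[(triethylsilyl)oxy]oct-1-en-3-yl 2-(bromomethyl)prop-2-enoate
Product: 17 (2S,3R)-3-{(4R,5R)-5-[(2S)-4-(bromomethyl)-5-oxo-2,5-dihydrofuran-2-yl]-4-methyl-5-[(triethylsilyl)oxy]pentyl}-3-methyloxirane-2-carbaldehyde
Conditions: second-generation Grubbs catalyst (H2IMes)(PCy3)Cl2Ru=CHPh (10 mol%), CH2Cl2 (5 mM), 40 °C
Reagents that add atoms: none
Why: Ring-closing metathesis between the vinyl group and the 1,1-disubstituted acrylate alkene forms the five-membered butenolide (C7=C11) with loss of ethene, as in the metathesis of methacrylates of allylic alcohols, and the ruthenium carbene tolerates epoxide, aldehyde and bromide.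

Step 13
Reactants: 17 (2S,3R)-3-{(4R,5R)-5-[(2S)-4-(bromomethyl)-5-oxo-2,5-dihydrofuran-2-yl]-4-methyl-5-[(triethylsilyl)oxy]pentyl}-3-methyloxirane-2-carbaldehyde
Product: 19 (4R,5R,6R,7R,8S,9R,10R)-4,5-epoxy-6-hydroxy-9-[(triethylsilyl)oxy]germacr-11(13)-en-12,8-olide, via allylchromium dichloride 18 (not isolated)
Conditions: CrCl2 (10 equiv), THF, rt, slow addition of 17 by syringe pump (final 2 mM); aq. NH4Cl at 0 °C
Reagents that add atoms: none
Why: CrCl2 reduces the allylic C13–Br bond of 17 by two single-electron transfers to the primary allylchromium species 18, which adds to the tethered C6 aldehyde through a six-membered chair transition state with allylic transposition, so that the new bond starts from C7 (the γ-carbon of the butenolide) and the endocyclic C7=C11 alkene becomes the exocyclic C11=C13 methylene of the final lactone. The closest known reaction type is the Nozaki–Hiyama–Kishi (Barbier-type) allylation of aldehydes with 2-(bromomethyl)acrylates and 3-(bromomethyl)furan-2(5H)-ones, which has also been used to close ten-membered germacranolide rings. The only ring closed is the ten-membered carbocycle, by a 10-exo-trig attack of C7 on the aldehyde carbon (the carbonyl oxygen and the C11=C13 bond both end up outside the new ring). C7 is controlled by the existing C8 centre, the aldehyde arm reaching the butenolide on the face anti to the C8–C9 bond so that H7 and H8 become trans; C6 is controlled by the chair transition state, in which the ring-locked allyl geometry (C8 trans to C13) and an equatorial C5 give the anti C6/C7 relationship, and this is the same face that Felkin–Anh attack anti to the C5–O bond of the (4R,5S)-epoxide selects, so the three elements are matched. The step needs γ- over α-attack (ten- versus twelve-membered ring), secured by the cyclic transition state of the allylchromium reagent, and ring closure over oligomerisation, secured by slow addition at high dilution. It also needs the lactone to stay on O8, which the kinetically inert trivalent chromium alkoxide and a cold neutral quench should secure, while divalent chromium leaves the silyl ether and the lactone untouched and should add faster than it opens the epoxy aldehyde.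

Step 14
Reactants: 19 (4R,5R,6R,7R,8S,9R,10R)-4,5-epoxy-6-hydroxy-9-[(triethylsilyl)oxy]germacr-11(13)-en-12,8-olide; 20 (2E)-2-methylbut-2-enoyl chloride (tigloyl chloride)
Product: 21 (4R,5R,6R,7R,8S,9R,10R)-4,5-epoxy-6-[(2E)-2-methylbut-2-enoyloxy]-9-[(triethylsilyl)oxy]germacr-11(13)-en-12,8-olide
Conditions: 20 (3 equiv), pyridine (6 equiv), DMAP (0.2 equiv), CH2Cl2, 0 °C to rt
Reagents that add atoms: none
Why: DMAP-catalysed acylation of the free C6 hydroxyl with tigloyl chloride and pyridine (too weak a base to form the vinylketene) installs the (E)-2-methylbut-2-enoate, the C9 oxygen being blocked as its silyl ether.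

Step 15
Reactants: 21 (4R,5R,6R,7R,8S,9R,10R)-4,5-epoxy-6-[(2E)-2-methylbut-2-enoyloxy]-9-[(triethylsilyl)oxy]germacr-11(13)-en-12,8-olide
Product: 22 (4R,5R,6R,7S,8S,9R,10R)-4,5-epoxy-9-hydroxy-6-[(2E)-2-methylbut-2-enoyloxy]germacr-11(13)-en-12,8-olide (CNP0165329.2)
Conditions: HF·pyridine, pyridine, THF, 0 °C
Reagents that add atoms: none
Why: Buffered HF·pyridine cleaves the secondary triethylsilyl ether under mildly acidic conditions that should spare the epoxide, the α-methylene lactone and the tiglate.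

**Compound list**

1 | hex-5-yn-1-ol | C#CCCCCO | starting material
2 | ethyl (triphenyl-λ5-phosphanylidene)acetate | CCOC(=O)C=P(c1ccccc1)(c1ccccc1)c1ccccc1 | starting material
3 | hex-5-ynal | C#CCCCC=O | intermediate
4 | ethyl (2E)-oct-2-en-7-ynoate | C#CCCC/C=C/C(=O)OCC | intermediate
5 | (2E)-oct-2-en-7-yn-1-ol | C#CCCC/C=C/CO | intermediate
6 | [(2S,3S)-3-(pent-4-yn-1-yl)oxiran-2-yl]methanol | C#CCCC[C@@H]1O[C@H]1CO | intermediate
7 | (2R,3R)-3-methyloct-7-yne-1,2-diol | C#CCCC[C@@H](C)[C@@H](O)CO | intermediate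
8 | (2R,3R)-3-methyl-1,2-bis[(triethylsilyl)oxy]oct-7-yne | C#CCCC[C@@H](C)[C@@H](O[Si](CC)(CC)CC)CO[Si](CC)(CC)CC | intermediate
9 | (2R,3R)-3-methyl-2-[(triethylsilyl)oxy]oct-7-ynal | C#CCCC[C@@H](C)[C@@H](O[Si](CC)(CC)CC)C=O | intermediate
10 | (3S,4R,5R)-5-methyl-4-[(triethylsilyl)oxy]dec-1-en-9-yn-3-ol | C#CCCC[C@@H](C)[C@@H](O[Si](CC)(CC)CC)[C@H](C=C)O | intermediate
11 | (E)-alkenyldimethylalane from 10 (Me2Al on the terminal alkene carbon cis to the new methyl; C8 hydroxyl as its dimethylaluminium alkoxide) | C[Al](C)/C=C(\C)CCC[C@@H](C)[C@@H](O[Si](CC)(CC)CC)[C@H](C=C)O[Al](C)C | intermediate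
12 | (2E,7R,8R,9S)-3,7-dimethyl-8-[(triethylsilyl)oxy]undeca-2,10-diene-1,9-diol | OC/C=C(\C)CCC[C@@H](C)[C@@H](O[Si](CC)(CC)CC)[C@H](C=C)O | intermediate
13 | (3S,4R,5R)-8-[(2R,3R)-3-(hydroxymethyl)-2-methyloxiran-2-yl]-5-methyl-4-[(triethylsilyl)oxy]oct-1-en-3-ol | OC[C@H]1O[C@]1(C)CCC[C@@H](C)[C@@H](O[Si](CC)(CC)CC)[C@H](C=C)O | intermediate
14 | (2S,3R)-3-{(4R,5R,6S)-6-hydroxy-4-methyl-5-[(triethylsilyl)oxy]oct-7-en-1-yl}-3-methyloxirane-2-carbaldehyde | O=C[C@H]1O[C@]1(C)CCC[C@@H](C)[C@@H](O[Si](CC)(CC)CC)[C@H](C=C)O | intermediate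
15 | 2-(bromomethyl)prop-2-enoic acid | C=C(CBr)C(=O)O | starting material
16 | (3S,4R,5R)-8-[(2R,3S)-3-formyl-2-methyloxiran-2-yl]-5-methyl-4-[(triethylsilyl)oxy]oct-1-en-3-yl 2-(bromomethyl)prop-2-enoate | O=C[C@H]1O[C@]1(C)CCC[C@@H](C)[C@@H](O[Si](CC)(CC)CC)[C@H](C=C)OC(=O)C(=C)CBr | intermediate
17 | (2S,3R)-3-{(4R,5R)-5-[(2S)-4-(bromomethyl)-5-oxo-2,5-dihydrofuran-2-yl]-4-methyl-5-[(triethylsilyl)oxy]pentyl}-3-methyloxirane-2-carbaldehyde | O=C[C@H]1O[C@]1(C)CCC[C@@H](C)[C@@H](O[Si](CC)(CC)CC)[C@H]2OC(=O)C(CBr)=C2 | intermediate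
18 | allylchromium dichloride derived from 17 (C13–CrCl2 in place of C13–Br) | O=C[C@H]1O[C@]1(C)CCC[C@@H](C)[C@@H](O[Si](CC)(CC)CC)[C@H]2OC(=O)C(C[Cr](Cl)Cl)=C2 | intermediate
19 | (4R,5R,6R,7R,8S,9R,10R)-4,5-epoxy-6-hydroxy-9-[(triethylsilyl)oxy]germacr-11(13)-en-12,8-olide | C=C1C(=O)O[C@@H]2[C@H](O[Si](CC)(CC)CC)[C@H](C)CCC[C@@]3(C)O[C@@H]3[C@H](O)[C@@H]12 | intermediate
20 | (2E)-2-methylbut-2-enoyl chloride (tigloyl chloride) | C/C=C(\C)C(=O)Cl | starting material
21 | (4R,5R,6R,7R,8S,9R,10R)-4,5-epoxy-6-[(2E)-2-methylbut-2-enoyloxy]-9-[(triethylsilyl)oxy]germacr-11(13)-en-12,8-olide | C=C1C(=O)O[C@@H]2[C@H](O[Si](CC)(CC)CC)[C@H](C)CCC[C@@]3(C)O[C@@H]3[C@H](OC(=O)/C(C)=C/C)[C@@H]12 | intermediate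
22 | (4R,5R,6R,7S,8S,9R,10R)-4,5-epoxy-9-hydroxy-6-[(2E)-2-methylbut-2-enoyloxy]germacr-11(13)-en-12,8-olide | C=C1C(=O)O[C@@H]2[C@H](O)[C@H](C)CCC[C@@]3(C)O[C@@H]3[C@H](OC(=O)/C(C)=C/C)[C@@H]12 | target

**Step count and risks**

Total step count: 15. Longest linear sequence: 15 steps (from 1 to 22).

Steps most likely to fail:

1. Step 13 (macrocyclisation). The flexible C1–C3 chain offers little preorganisation, so ring closure may lose to intermolecular coupling, and the α,β-epoxy aldehyde may be opened reductively by divalent chromium before allyl transfer. Fallback (sets out from 12, returns at 19): the epoxide is installed after ring closure, so the cyclisation runs on a conjugated enal whose (E)-alkene stiffens the chain. TEMPO/PhI(OAc)2 oxidation of the primary allylic alcohol of 12 gives (2E,7R,8R,9S)-9-hydroxy-3,7-dimethyl-8-[(triethylsilyl)oxy]undeca-2,10-dienal F1. Steglich esterification with 15 gives (3S,4R,5R,9E)-5,9-dimethyl-11-oxo-4-[(triethylsilyl)oxy]undeca-1,9-dien-3-yl 2-(bromomethyl)prop-2-enoate F2. Ring-closing metathesis gives (2E,7R,8R)-8-[(2S)-4-(bromomethyl)-5-oxo-2,5-dihydrofuran-2-yl]-3,7-dimethyl-8-[(triethylsilyl)oxy]oct-2-enal F3. CrCl2 at high dilution closes the ring to (4E,6S,7R,8S,9R,10R)-6-hydroxy-9-[(triethylsilyl)oxy]germacra-4,11(13)-dien-12,8-olide F4, which has the same spatial arrangement at C6 as 19. Sharpless epoxidation of F4 (Ti(OiPr)4, D-(−)-diethyl tartrate, t-BuOOH), which is the matched, anti-selective case for this secondary carbinol, should then give 19.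

2. Step 12 (ring-closing metathesis). The ruthenium alkylidene may turn over poorly on the electron-poor 1,1-disubstituted alkene that carries the allylic bromide, or the bromide may be ionised by the catalyst. Fallback (sets out from 14, returns at 17): the bromide is introduced after the metathesis. Steglich esterification of 14 with 2-{[(4-methoxybenzyl)oxy]methyl}prop-2-enoic acid gives (3S,4R,5R)-8-[(2R,3S)-3-formyl-2-methyloxiran-2-yl]-5-methyl-4-[(triethylsilyl)oxy]oct-1-en-3-yl 2-{[(4-methoxybenzyl)oxy]methyl}prop-2-enoate F5. Ring-closing metathesis gives the 4-{[(4-methoxybenzyl)oxy]methyl} analogue of 17 F6. DDQ in CH2Cl2/pH 7 buffer gives the 4-(hydroxymethyl) analogue of 17 F7. MsCl/Et3N at −20 °C gives the 4-{[(methylsulfonyl)oxy]methyl} analogue of 17 F8, and LiBr in acetone displaces the mesylate to give 17.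

3. Step 7 (vinyl addition). Facial discrimination in the Grignard addition may be insufficient, so that a large share of the C8 epimer forms. Fallback (sets out from 9, returns at 10): the addition is run as before, and the separated epimer (3R,4R,5R)-5-methyl-4-[(triethylsilyl)oxy]dec-1-en-9-yn-3-ol F9 is inverted by a Mitsunobu reaction (4-nitrobenzoic acid, PPh3, DIAD, THF) to (3S,4R,5R)-5-methyl-4-[(triethylsilyl)oxy]dec-1-en-9-yn-3-yl 4-nitrobenzoate F10. Brief methanolysis (K2CO3, MeOH, 0 °C) then gives 10.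

**Further compounds**

F1 | step 13 | (2E,7R,8R,9S)-9-hydroxy-3,7-dimethyl-8-[(triethylsilyl)oxy]undeca-2,10-dienal | O=C/C=C(\C)CCC[C@@H](C)[C@@H](O[Si](CC)(CC)CC)[C@H](C=C)O
F2 | step 13 | (3S,4R,5R,9E)-5,9-dimethyl-11-oxo-4-[(triethylsilyl)oxy]undeca-1,9-dien-3-yl 2-(bromomethyl)prop-2-enoate | O=C/C=C(\C)CCC[C@@H](C)[C@@H](O[Si](CC)(CC)CC)[C@H](C=C)OC(=O)C(=C)CBr
F3 | step 13 | (2E,7R,8R)-8-[(2S)-4-(bromomethyl)-5-oxo-2,5-dihydrofuran-2-yl]-3,7-dimethyl-8-[(triethylsilyl)oxy]oct-2-enal | O=C/C=C(\C)CCC[C@@H](C)[C@@H](O[Si](CC)(CC)CC)[C@H]1OC(=O)C(CBr)=C1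
F4 | step 13 | (4E,6S,7R,8S,9R,10R)-6-hydroxy-9-[(triethylsilyl)oxy]germacra-4,11(13)-dien-12,8-olide | C=C1C(=O)O[C@@H]2[C@H](O[Si](CC)(CC)CC)[C@H](C)CCC/C(C)=C/[C@H](O)[C@@H]12
F5 | step 12 | (3S,4R,5R)-8-[(2R,3S)-3-formyl-2-methyloxiran-2-yl]-5-methyl-4-[(triethylsilyl)oxy]oct-1-en-3-yl 2-{[(4-methoxybenzyl)oxy]methyl}prop-2-enoate | O=C[C@H]1O[C@]1(C)CCC[C@@H](C)[C@@H](O[Si](CC)(CC)CC)[C@H](C=C)OC(=O)C(=C)COCc1ccc(OC)cc1
F6 | step 12 | (2S,3R)-3-{(4R,5R)-5-[(2S)-4-{[(4-methoxybenzyl)oxy]methyl}-5-oxo-2,5-dihydrofuran-2-yl]-4-methyl-5-[(triethylsilyl)oxy]pentyl}-3-methyloxirane-2-carbaldehyde | O=C[C@H]1O[C@]1(C)CCC[C@@H](C)[C@@H](O[Si](CC)(CC)CC)[C@H]2OC(=O)C(COCc3ccc(OC)cc3)=C2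
F7 | step 12 | (2S,3R)-3-{(4R,5R)-5-[(2S)-4-(hydroxymethyl)-5-oxo-2,5-dihydrofuran-2-yl]-4-methyl-5-[(triethylsilyl)oxy]pentyl}-3-methyloxirane-2-carbaldehyde | O=C[C@H]1O[C@]1(C)CCC[C@@H](C)[C@@H](O[Si](CC)(CC)CC)[C@H]2OC(=O)C(CO)=C2
F8 | step 12 | (2S,3R)-3-{(4R,5R)-4-methyl-5-[(2S)-4-{[(methylsulfonyl)oxy]methyl}-5-oxo-2,5-dihydrofuran-2-yl]-5-[(triethylsilyl)oxy]pentyl}-3-methyloxirane-2-carbaldehyde | O=C[C@H]1O[C@]1(C)CCC[C@@H](C)[C@@H](O[Si](CC)(CC)CC)[C@H]2OC(=O)C(COS(C)(=O)=O)=C2
F9 | step 7 | (3R,4R,5R)-5-methyl-4-[(triethylsilyl)oxy]dec-1-en-9-yn-3-ol | C#CCCC[C@@H](C)[C@@H](O[Si](CC)(CC)CC)[C@@H](C=C)O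
F10 | step 7 | (3S,4R,5R)-5-methyl-4-[(triethylsilyl)oxy]dec-1-en-9-yn-3-yl 4-nitrobenzoate | C#CCCC[C@@H](C)[C@@H](O[Si](CC)(CC)CC)[C@H](C=C)OC(=O)c1ccc(cc1)[N+](=O)[O-]
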